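## Retrosynthetic overview

1. The quaternary centre (chain C3) comes from Zweifel vinylation of tertiary allylic boronic ester 39, made by lithiation–borylation (stereospecific 1,2-metallate shift) of allylic carbamate 36 with ring boronic ester 10.
2. Carbamate 36 comes from a selenium-mediated Zweifel coupling (C5–C6 bond, E-alkene) of secondary boronic ester 27 with iodoalkenyl carbamate 31, made from (S)-but-3-yn-2-ol.
3. Boronic ester 27 is built by iterative boronic-ester homologation of isopropyl-Bpin: four reagent-controlled CH(CH3) insertions and two CH2CH2 spacers.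
4. The only ring is formed by one-carbon ring expansion (β-oxido carbenoid 1,2-shift) of (S)-2,2,3-trimethylcyclopentanone. The enolate formed is borylmethylated in the same flask (sets ring C2), then methylenation and CH2 homologation give 10.
5. The cyclopentanone comes from Cu-catalysed asymmetric conjugate methylation and enolate methylation of 2-methylcyclopent-2-enone.

Assumption: the SMILES is read as ring C2 (S, side chain) and ring C6 (S, methyl) trans, chain C3 S, C6 R, C9 R, C10 S, C13 R, 4E (numbering as in the name of 42); pinacol on boron is treated as a protecting group and both enantiomers of 1-(tributylstannyl)ethyl 2,4,6-triisopropylbenzoate as stock reagents.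

## Route

Step 1
Reactants: 1 2-methylcyclopent-2-en-1-one
Product: 3 (3S)-2,2,3-trimethylcyclopentan-1-one, via magnesium enolate 2 (not isolated)
Conditions: MeMgBr, Cu(OTf)2 (3 mol %), chiral imidazolinium NHC precursor (4 mol %, enantiomer giving 3S), Et2O, −30 °C; then MeI, DMPU, −30 °C → rt
Reagents that add atoms: methylmagnesium bromide C[Mg]Br; iodomethane CI
Why: Copper-catalysed asymmetric conjugate addition of the Grignard reagent to the α-substituted enone (ligand control sets C3 as S) followed by C-methylation of the magnesium enolate (conjugate addition–enolate alkylation) gives the gem-dimethyl ketone, whose quaternary carbon is not stereogenic.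

Step 2
Reactants: 3 (3S)-2,2,3-trimethylcyclopentan-1-one
Product: 7 (2R,4S)-3,3,4-trimethyl-2-[(4,4,5,5-tetramethyl-1,3,2-dioxaborolan-2-yl)methyl]cyclohexan-1-one, via lithium alkoxide 4 (not isolated), via carbenoid 5 (not isolated), via lithium enolate 6 (not isolated)
Conditions: CH2Br2, lithium 2,2,6,6-tetramethylpiperidide, THF, −78 °C; n-BuLi, −95 → −20 °C; ICH2Bpin, DMPU, −78 → 0 °C
Reagents that add atoms: dibromomethane BrCBr; 2-(iodomethyl)-4,4,5,5-tetramethyl-1,3,2-dioxaborolane ICB1OC(C)(C)C(C)(C)O1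
Why: Proposed new method: an interrupted Taguchi–Yamamoto–Nozaki ring enlargement in which LiCHBr2 adds to the ketone, Br–Li exchange gives the β-oxido carbenoid, the more substituted (quaternary) α-carbon migrates to the carbenoid carbon with loss of bromide (non-pericyclic 1,2-shift, ring expansion) to give regiospecifically the lithium enolate flanked by the quaternary carbon, and this enolate is C-alkylated in the same flask by ICH2Bpin (SN2 reactivity raised by the adjacent boron) on the face anti to the pseudoaxial methyl of the half-chair that keeps the C4 methyl pseudoequatorial, so the new C2 substituent is trans to the C4 methyl; closest known reaction type: β-oxido carbenoid ring enlargement of cycloalkanones with protonation or silylation of the enolate, and alkylation of preformed lithium enolates with halomethylboronic esters.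

Step 3
Reactants: 7 (2R,4S)-3,3,4-trimethyl-2-[(4,4,5,5-tetramethyl-1,3,2-dioxaborolan-2-yl)methyl]cyclohexan-1-one
Product: 8 4,4,5,5-tetramethyl-2-{[(1S,3S)-2,2,3-trimethyl-6-methylidenecyclohexyl]methyl}-1,3,2-dioxaborolane
Conditions: Zn, CH2Br2, TiCl4, THF/CH2Cl2, 0 °C → rt
Reagents that add atoms: dibromomethane BrCBr
Why: Lombardo–Takai methylenation with the non-basic CH2(ZnBr)2/TiCl4 reagent converts the hindered ketone into the exocyclic alkene without epimerising the adjacent tertiary centre (its only stereolabile stage) and should leave the pinacol boronate intact.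

Step 4
Reactants: 8 4,4,5,5-tetramethyl-2-{[(1S,3S)-2,2,3-trimethyl-6-methylidenecyclohexyl]methyl}-1,3,2-dioxaborolane
Product: 10 4,4,5,5-tetramethyl-2-{2-[(1S,3S)-2,2,3-trimethyl-6-methylidenecyclohexyl]ethyl}-1,3,2-dioxaborolane, via chloromethyl boronate 9 (not isolated)
Conditions: BrCH2Cl, n-BuLi, THF, −78 °C → rt
Reagents that add atoms: bromochloromethane ClCBr
Why: Matteson homologation: LiCH2Cl made in situ adds to boron and the primary alkyl group undergoes the 1,2-metallate shift with loss of chloride on warming, inserting one CH2 without touching the stereocentres.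

Step 5
Reactants: 11 4,4,5,5-tetramethyl-2-(propan-2-yl)-1,3,2-dioxaborolane
Product: 13 4,4,5,5-tetramethyl-2-[(2S)-3-methylbutan-2-yl]-1,3,2-dioxaborolane, via boronate complex 12 (not isolated)
Conditions: (R)-Bu3SnCH(CH3)O2CAr (Ar = 2,4,6-triisopropylphenyl), n-BuLi, Et2O, −78 °C; then 11; −78 → 40 °C
Reagents that add atoms: (1R)-1-(tributylstannyl)ethyl 2,4,6-tri(propan-2-yl)benzoate C[C@H](OC(=O)c1c(C(C)C)cc(C(C)C)cc1C(C)C)[Sn](CCCC)(CCCC)CCCC
Why: Aggarwal lithiation–borylation: tin–lithium exchange gives the configurationally stable (R)-lithiated benzoate, which adds to boron with retention, and the isopropyl group then undergoes the stereospecific 1,2-metallate shift with inversion at the carbenoid carbon, which sets chain C13.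

Step 6
Reactants: 13 4,4,5,5-tetramethyl-2-[(2S)-3-methylbutan-2-yl]-1,3,2-dioxaborolane
Product: 17 2-[(3R)-3,4-dimethylpentyl]-4,4,5,5-tetramethyl-1,3,2-dioxaborolane, via chloromethyl boronate 14 (not isolated), via boronic ester 15 (not isolated), via chloromethyl boronate 16 (not isolated)
Conditions: BrCH2Cl, n-BuLi, THF, −78 °C → rt; then the same again in the same flask
Reagents that add atoms: bromochloromethane ClCBr
Why: Two consecutive Matteson homologations in one flask (LiCH2Cl addition, then 1,2-metallate shift with retention at the migrating stereocentre on warming, excess carbenoid decomposing before the next cycle) install the C11–C12 spacer.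

Step 7
Reactants: 17 2-[(3R)-3,4-dimethylpentyl]-4,4,5,5-tetramethyl-1,3,2-dioxaborolane
Product: 19 2-[(2S,5R)-5,6-dimethylheptan-2-yl]-4,4,5,5-tetramethyl-1,3,2-dioxaborolane, via boronate complex 18 (not isolated)
Conditions: (R)-Bu3SnCH(CH3)O2CAr, n-BuLi, Et2O, −78 °C; then 17; −78 → 40 °C
Reagents that add atoms: (1R)-1-(tributylstannyl)ethyl 2,4,6-tri(propan-2-yl)benzoate C[C@H](OC(=O)c1c(C(C)C)cc(C(C)C)cc1C(C)C)[Sn](CCCC)(CCCC)CCCC
Why: Lithiation–borylation as in step 5: the (R)-carbenoid carbon is inverted in the 1,2-metallate shift of the primary alkyl group, which sets chain C10 by reagent control.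

Step 8
Reactants: 19 2-[(2S,5R)-5,6-dimethylheptan-2-yl]-4,4,5,5-tetramethyl-1,3,2-dioxaborolane
Product: 21 4,4,5,5-tetramethyl-2-[(2S,3S,6R)-3,6,7-trimethyloctan-2-yl]-1,3,2-dioxaborolane, via boronate complex 20 (not isolated)
Conditions: (R)-Bu3SnCH(CH3)O2CAr, n-BuLi, Et2O, −78 °C; then 19; −78 → 40 °C
Reagents that add atoms: (1R)-1-(tributylstannyl)ethyl 2,4,6-tri(propan-2-yl)benzoate C[C@H](OC(=O)c1c(C(C)C)cc(C(C)C)cc1C(C)C)[Sn](CCCC)(CCCC)CCCC
Why: Lithiation–borylation in which the secondary alkyl group migrates with retention while the (R)-carbenoid carbon is inverted, which sets chain C9 and gives the anti 9,10-dimethyl pair under reagent control.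

Step 9
Reactants: 21 4,4,5,5-tetramethyl-2-[(2S,3S,6R)-3,6,7-trimethyloctan-2-yl]-1,3,2-dioxaborolane
Product: 25 4,4,5,5-tetramethyl-2-[(3R,4S,7R)-3,4,7,8-tetramethylnonyl]-1,3,2-dioxaborolane, via chloromethyl boronate 22 (not isolated), via boronic ester 23 (not isolated), via chloromethyl boronate 24 (not isolated)
Conditions: BrCH2Cl, n-BuLi, THF, −78 °C → rt; then the same again in the same flask
Reagents that add atoms: bromochloromethane ClCBr
Why: Double Matteson homologation as in step 6 (stereoretentive 1,2-metallate shifts) installs the C7–C8 spacer.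

Step 10
Reactants: 25 4,4,5,5-tetramethyl-2-[(3R,4S,7R)-3,4,7,8-tetramethylnonyl]-1,3,2-dioxaborolane
Product: 27 4,4,5,5-tetramethyl-2-[(2R,5R,6S,9R)-5,6,9,10-tetramethylundecan-2-yl]-1,3,2-dioxaborolane, via boronate complex 26 (not isolated)
Conditions: (S)-Bu3SnCH(CH3)O2CAr, n-BuLi, Et2O, −78 °C; then 25; −78 → 40 °C
Reagents that add atoms: (1S)-1-(tributylstannyl)ethyl 2,4,6-tri(propan-2-yl)benzoate C[C@@H](OC(=O)c1c(C(C)C)cc(C(C)C)cc1C(C)C)[Sn](CCCC)(CCCC)CCCC
Why: Lithiation–borylation with the enantiomeric (S)-carbenoid (retentive borylation, invertive 1,2-metallate shift) sets chain C6.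

Step 11
Reactants: 28 (2S)-but-3-yn-2-ol
Product: 29 (2S)-but-3-yn-2-yl N,N-di(propan-2-yl)carbamate
Conditions: NaH, ClC(O)N(i-Pr)2, THF, 0 → 60 °C
Reagents that add atoms: N,N-di(propan-2-yl)carbamoyl chloride CC(C)N(C(C)C)C(Cl)=O
Why: O-Carbamoylation of the sodium alkoxide leaves the chiral-pool stereocentre (future chain C3) untouched and installs the directing and leaving group for step 14.

Step 12
Reactants: 29 (2S)-but-3-yn-2-yl N,N-di(propan-2-yl)carbamate
Product: 31 (2S,3E)-4-iodobut-3-en-2-yl N,N-di(propan-2-yl)carbamate, via alkenylzirconocene 30 (not isolated)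
Conditions: Cp2Zr(H)Cl (1.1 equiv), THF, rt; then I2, 0 °C
Reagents that add atoms: iodine II
Why: Hydrozirconation of the terminal alkyne (syn, zirconium at the terminal carbon) and iodinolysis with retention give the E-vinyl iodide.

Step 13
Reactants: 31 (2S,3E)-4-iodobut-3-en-2-yl N,N-di(propan-2-yl)carbamate; 27 4,4,5,5-tetramethyl-2-[(2R,5R,6S,9R)-5,6,9,10-tetramethylundecan-2-yl]-1,3,2-dioxaborolane
Product: 36 (2S,3E,5R,8R,9S,12R)-5,8,9,12,13-pentamethyltetradec-3-en-2-yl N,N-di(propan-2-yl)carbamate, via alkenyllithium 32 (not isolated), via boronate complex 33 (not isolated), via selenide 34 (not isolated), via selenoxide 35 (not isolated)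
Conditions: 31, t-BuLi (2 equiv), Et2O/THF, −78 °C; then 27, −78 → 0 °C; PhSeCl, −78 °C; mCPBA, −45 °C → rt
Reagents that add atoms: none
Why: Zweifel-type olefination in its selenium-mediated variant: the (E)-alkenyllithium forms the boronate with 27, PhSe+ triggers the anti 1,2-metallate shift of the secondary alkyl group (retention at chain C6), and selenoxide syn-elimination of boron and selenium gives the E-alkene and the C5–C6 bond.

Step 14
Reactants: 36 (2S,3E,5R,8R,9S,12R)-5,8,9,12,13-pentamethyltetradec-3-en-2-yl N,N-di(propan-2-yl)carbamate; 10 4,4,5,5-tetramethyl-2-{2-[(1S,3S)-2,2,3-trimethyl-6-methylidenecyclohexyl]ethyl}-1,3,2-dioxaborolane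
Product: 39 4,4,5,5-tetramethyl-2-{(3S,4E,6R,9R,10S,13R)-3,6,9,10,13,14-hexamethyl-1-[(1S,3S)-2,2,3-trimethyl-6-methylidenecyclohexyl]pentadec-4-en-3-yl}-1,3,2-dioxaborolane, via lithiated carbamate 37 (not isolated), via boronate complex 38 (not isolated)
Conditions: s-BuLi, TMEDA, Et2O, −78 °C; then 10, −78 °C; MgBr2·OEt2, MeOH, −78 °C → rt
Reagents that add atoms: none
Why: Hoppe–Aggarwal lithiation–borylation of a secondary allylic carbamate: deprotonation and α-borylation by the primary boronic ester both proceed with retention (assumed, as for pinacol esters with benzylic carbamates), and the 1,2-metallate shift of the ring-ethyl group displaces the carbamate with inversion, which fixes the fully substituted carbon (3S).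

Step 15
Reactants: 39 4,4,5,5-tetramethyl-2-{(3S,4E,6R,9R,10S,13R)-3,6,9,10,13,14-hexamethyl-1-[(1S,3S)-2,2,3-trimethyl-6-methylidenecyclohexyl]pentadec-4-en-3-yl}-1,3,2-dioxaborolane
Product: 42 (2S,6S)-2-[(3S,4E,6R,9R,10S,13R)-3-ethenyl-3,6,9,10,13,14-hexamethylpentadec-4-en-1-yl]-1,1,6-trimethyl-3-methylidenecyclohexane, via vinyl boronate complex 40 (not isolated), via iodo boronic ester 41 (not isolated)
Conditions: CH2=CHMgBr, THF/DMSO, 0 °C → rt; I2, THF, −78 °C; NaOMe, MeOH, −78 °C → rt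
Reagents that add atoms: vinylmagnesium bromide C=C[Mg]Br
Why: Zweifel olefination: iodination of the vinyl boronate triggers the 1,2-metallate shift of the tertiary carbon with retention, and methoxide-induced anti-elimination of boron and iodine leaves the vinyl group on the quaternary stereocentre (3S).

## Compound list

1 | 2-methylcyclopent-2-en-1-one | CC1=CCCC1=O | starting material
2 | bromomagnesium (3S)-2,3-dimethylcyclopent-1-en-1-olate | C[C@H]1CCC(O[Mg]Br)=C1C | intermediate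
3 | (3S)-2,2,3-trimethylcyclopentan-1-one | C[C@H]1CCC(=O)C1(C)C | intermediate
4 | lithium (3S)-1-(dibromomethyl)-2,2,3-trimethylcyclopentan-1-olate (both C1 epimers) | C[C@H]1CCC(O[Li])(C(Br)Br)C1(C)C | intermediate
5 | lithium (3S)-1-[bromo(lithio)methyl]-2,2,3-trimethylcyclopentan-1-olate | C[C@H]1CCC(O[Li])(C([Li])Br)C1(C)C | intermediate
6 | lithium (4S)-3,3,4-trimethylcyclohex-1-en-1-olate | C[C@H]1CCC(O[Li])=CC1(C)C | intermediate
7 | (2R,4S)-3,3,4-trimethyl-2-[(4,4,5,5-tetramethyl-1,3,2-dioxaborolan-2-yl)methyl]cyclohexan-1-one | B1(OC(C)(C)C(C)(C)O1)C[C@H]2C(=O)CC[C@H](C)C2(C)C | intermediate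
8 | 4,4,5,5-tetramethyl-2-{[(1S,3S)-2,2,3-trimethyl-6-methylidenecyclohexyl]methyl}-1,3,2-dioxaborolane | B1(OC(C)(C)C(C)(C)O1)C[C@H]2C(=C)CC[C@H](C)C2(C)C | intermediate
9 | lithium (chloromethyl)(pinacolato){[(1S,3S)-2,2,3-trimethyl-6-methylidenecyclohexyl]methyl}borate | [Li+].ClC[B-]1(C[C@H]2C(=C)CC[C@H](C)C2(C)C)OC(C)(C)C(C)(C)O1 | intermediate
10 | 4,4,5,5-tetramethyl-2-{2-[(1S,3S)-2,2,3-trimethyl-6-methylidenecyclohexyl]ethyl}-1,3,2-dioxaborolane | B1(OC(C)(C)C(C)(C)O1)CC[C@H]2C(=C)CC[C@H](C)C2(C)C | intermediate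
11 | 4,4,5,5-tetramethyl-2-(propan-2-yl)-1,3,2-dioxaborolane | CC(C)B1OC(C)(C)C(C)(C)O1 | starting material
12 | lithium (pinacolato)(propan-2-yl)[(1R)-1-{[2,4,6-tri(propan-2-yl)benzoyl]oxy}ethyl]borate | [Li+].C[C@H](OC(=O)c1c(C(C)C)cc(C(C)C)cc1C(C)C)[B-]1(C(C)C)OC(C)(C)C(C)(C)O1 | intermediate
13 | 4,4,5,5-tetramethyl-2-[(2S)-3-methylbutan-2-yl]-1,3,2-dioxaborolane | B1(OC(C)(C)C(C)(C)O1)[C@@H](C)C(C)C | intermediate
14 | lithium (chloromethyl)[(2S)-3-methylbutan-2-yl](pinacolato)borate | [Li+].ClC[B-]1([C@@H](C)C(C)C)OC(C)(C)C(C)(C)O1 | intermediate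
15 | 2-[(2R)-2,3-dimethylbutyl]-4,4,5,5-tetramethyl-1,3,2-dioxaborolane | B1(OC(C)(C)C(C)(C)O1)C[C@@H](C)C(C)C | intermediate
16 | lithium (chloromethyl)[(2R)-2,3-dimethylbutyl](pinacolato)borate | [Li+].ClC[B-]1(C[C@@H](C)C(C)C)OC(C)(C)C(C)(C)O1 | intermediate
17 | 2-[(3R)-3,4-dimethylpentyl]-4,4,5,5-tetramethyl-1,3,2-dioxaborolane | B1(OC(C)(C)C(C)(C)O1)CC[C@@H](C)C(C)C | intermediate
18 | lithium [(3R)-3,4-dimethylpentyl](pinacolato)[(1R)-1-{[2,4,6-tri(propan-2-yl)benzoyl]oxy}ethyl]borate | [Li+].C[C@H](OC(=O)c1c(C(C)C)cc(C(C)C)cc1C(C)C)[B-]1(CC[C@@H](C)C(C)C)OC(C)(C)C(C)(C)O1 | intermediate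
19 | 2-[(2S,5R)-5,6-dimethylheptan-2-yl]-4,4,5,5-tetramethyl-1,3,2-dioxaborolane | B1(OC(C)(C)C(C)(C)O1)[C@@H](C)CC[C@@H](C)C(C)C | intermediate
20 | lithium [(2S,5R)-5,6-dimethylheptan-2-yl](pinacolato)[(1R)-1-{[2,4,6-tri(propan-2-yl)benzoyl]oxy}ethyl]borate | [Li+].C[C@H](OC(=O)c1c(C(C)C)cc(C(C)C)cc1C(C)C)[B-]1([C@@H](C)CC[C@@H](C)C(C)C)OC(C)(C)C(C)(C)O1 | intermediate
21 | 4,4,5,5-tetramethyl-2-[(2S,3S,6R)-3,6,7-trimethyloctan-2-yl]-1,3,2-dioxaborolane | B1(OC(C)(C)C(C)(C)O1)[C@@H](C)[C@@H](C)CC[C@@H](C)C(C)C | intermediate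
22 | lithium (chloromethyl)(pinacolato)[(2S,3S,6R)-3,6,7-trimethyloctan-2-yl]borate | [Li+].ClC[B-]1([C@@H](C)[C@@H](C)CC[C@@H](C)C(C)C)OC(C)(C)C(C)(C)O1 | intermediate
23 | 4,4,5,5-tetramethyl-2-[(2R,3S,6R)-2,3,6,7-tetramethyloctyl]-1,3,2-dioxaborolane | B1(OC(C)(C)C(C)(C)O1)C[C@@H](C)[C@@H](C)CC[C@@H](C)C(C)C | intermediate
24 | lithium (chloromethyl)(pinacolato)[(2R,3S,6R)-2,3,6,7-tetramethyloctyl]borate | [Li+].ClC[B-]1(C[C@@H](C)[C@@H](C)CC[C@@H](C)C(C)C)OC(C)(C)C(C)(C)O1 | intermediate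
25 | 4,4,5,5-tetramethyl-2-[(3R,4S,7R)-3,4,7,8-tetramethylnonyl]-1,3,2-dioxaborolane | B1(OC(C)(C)C(C)(C)O1)CC[C@@H](C)[C@@H](C)CC[C@@H](C)C(C)C | intermediate
26 | lithium (pinacolato)[(3R,4S,7R)-3,4,7,8-tetramethylnonyl][(1S)-1-{[2,4,6-tri(propan-2-yl)benzoyl]oxy}ethyl]borate | [Li+].C[C@@H](OC(=O)c1c(C(C)C)cc(C(C)C)cc1C(C)C)[B-]1(CC[C@@H](C)[C@@H](C)CC[C@@H](C)C(C)C)OC(C)(C)C(C)(C)O1 | intermediate
27 | 4,4,5,5-tetramethyl-2-[(2R,5R,6S,9R)-5,6,9,10-tetramethylundecan-2-yl]-1,3,2-dioxaborolane | B1(OC(C)(C)C(C)(C)O1)[C@H](C)CC[C@@H](C)[C@@H](C)CC[C@@H](C)C(C)C | intermediate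
28 | (2S)-but-3-yn-2-ol | C[C@H](O)C#C | starting material
29 | (2S)-but-3-yn-2-yl N,N-di(propan-2-yl)carbamate | C[C@H](OC(=O)N(C(C)C)C(C)C)C#C | intermediate
30 | chlorobis(cyclopentadienyl)[(1E,3S)-3-{[di(propan-2-yl)carbamoyl]oxy}but-1-en-1-yl]zirconium | C[C@H](OC(=O)N(C(C)C)C(C)C)/C=C/[Zr](Cl)(C1C=CC=C1)C1C=CC=C1 | intermediate
31 | (2S,3E)-4-iodobut-3-en-2-yl N,N-di(propan-2-yl)carbamate | C[C@H](OC(=O)N(C(C)C)C(C)C)/C=C/I | intermediate
32 | (2S,3E)-4-lithiobut-3-en-2-yl N,N-di(propan-2-yl)carbamate | C[C@H](OC(=O)N(C(C)C)C(C)C)/C=C/[Li] | intermediate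
33 | lithium boronate complex of 32 and 27 (alkenyl and secondary alkyl on boron) | [Li+].C[C@H](OC(=O)N(C(C)C)C(C)C)/C=C/[B-]1([C@H](C)CC[C@@H](C)[C@@H](C)CC[C@@H](C)C(C)C)OC(C)(C)C(C)(C)O1 | intermediate
34 | (2S,5R,8R,9S,12R)-5,8,9,12,13-pentamethyl-3-(phenylselanyl)-4-(4,4,5,5-tetramethyl-1,3,2-dioxaborolan-2-yl)tetradecan-2-yl N,N-di(propan-2-yl)carbamate (anti-addition product, one of the two C3/C4 diastereomers shown; both give the same E-alkene) | C[C@H](OC(=O)N(C(C)C)C(C)C)[C@H]([Se]c1ccccc1)[C@@H](B2OC(C)(C)C(C)(C)O2)[C@H](C)CC[C@@H](C)[C@@H](C)CC[C@@H](C)C(C)C | intermediate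
35 | selenoxide of 34 | C[C@H](OC(=O)N(C(C)C)C(C)C)[C@H]([Se](=O)c1ccccc1)[C@@H](B2OC(C)(C)C(C)(C)O2)[C@H](C)CC[C@@H](C)[C@@H](C)CC[C@@H](C)C(C)C | intermediate
36 | (2S,3E,5R,8R,9S,12R)-5,8,9,12,13-pentamethyltetradec-3-en-2-yl N,N-di(propan-2-yl)carbamate | C[C@H](OC(=O)N(C(C)C)C(C)C)/C=C/[C@H](C)CC[C@@H](C)[C@@H](C)CC[C@@H](C)C(C)C | intermediate
37 | 36 lithiated at C2 (α to oxygen, lithium in place of hydrogen) | C[C@@](OC(=O)N(C(C)C)C(C)C)([Li])/C=C/[C@H](C)CC[C@@H](C)[C@@H](C)CC[C@@H](C)C(C)C | intermediate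
38 | lithium boronate complex of 37 and 10 | [Li+].C[C@](OC(=O)N(C(C)C)C(C)C)(/C=C/[C@H](C)CC[C@@H](C)[C@@H](C)CC[C@@H](C)C(C)C)[B-]1(CC[C@H]2C(=C)CC[C@H](C)C2(C)C)OC(C)(C)C(C)(C)O1 | intermediate
39 | 4,4,5,5-tetramethyl-2-{(3S,4E,6R,9R,10S,13R)-3,6,9,10,13,14-hexamethyl-1-[(1S,3S)-2,2,3-trimethyl-6-methylidenecyclohexyl]pentadec-4-en-3-yl}-1,3,2-dioxaborolane | B1(OC(C)(C)C(C)(C)O1)[C@@](C)(/C=C/[C@H](C)CC[C@@H](C)[C@@H](C)CC[C@@H](C)C(C)C)CC[C@H]2C(=C)CC[C@H](C)C2(C)C | intermediate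
40 | bromomagnesium vinyl boronate complex of 39 | [Br-].[Mg+2].C=C[B-]1([C@@](C)(/C=C/[C@H](C)CC[C@@H](C)[C@@H](C)CC[C@@H](C)C(C)C)CC[C@H]2C(=C)CC[C@H](C)C2(C)C)OC(C)(C)C(C)(C)O1 | intermediate
41 | 2-iodo-1-(tertiary alkyl)ethyl boronic ester from 40 (CH(Bpin)CH2I on the quaternary carbon, both epimers at the boron-bearing carbon) | ICC(B1OC(C)(C)C(C)(C)O1)[C@@](C)(/C=C/[C@H](C)CC[C@@H](C)[C@@H](C)CC[C@@H](C)C(C)C)CC[C@H]2C(=C)CC[C@H](C)C2(C)C | intermediate
42 | (2S,6S)-2-[(3S,4E,6R,9R,10S,13R)-3-ethenyl-3,6,9,10,13,14-hexamethylpentadec-4-en-1-yl]-1,1,6-trimethyl-3-methylidenecyclohexane | C=C[C@@](C)(/C=C/[C@H](C)CC[C@@H](C)[C@@H](C)CC[C@@H](C)C(C)C)CC[C@H]1C(=C)CC[C@H](C)C1(C)C | target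

## Step count and risks

Total steps: 15. Longest linear sequence: 9 (steps 5–10, 13, 14, 15).

**Step 2 (the proposed new ring-expansion and borylmethylation cascade).** LiCHBr2 may add poorly to the hindered ketone, the CH2 carbon may migrate instead of the quaternary one, or the enolate may be O-alkylated. The fallback uses known chemistry, sets out from 3 and comes back at 10. LiCH(SPh)2 (from CH2(SPh)2 and n-BuLi, THF, −78 °C) adds to 3 to give (3S)-1-[bis(phenylsulfanyl)methyl]-2,2,3-trimethylcyclopentan-1-ol F1. CuOTf and i-Pr2NEt in benzene at 78 °C (Cohen cationic semipinacol ring expansion, the more substituted carbon migrates) give (4S)-3,3,4-trimethyl-2-(phenylsulfanyl)cyclohexan-1-one F2. Bu3SnH/AIBN with excess vinyl-Bpin in benzene at 80 °C (Giese addition of the α-keto radical, C–C bond formed anti to the pseudoaxial methyl) gives (2R,4S)-3,3,4-trimethyl-2-[2-(4,4,5,5-tetramethyl-1,3,2-dioxaborolan-2-yl)ethyl]cyclohexan-1-one F3. Lombardo–Takai methylenation (Zn, CH2Br2, TiCl4) of F3 gives 10 directly, so steps 3 and 4 are not needed.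

**Step 13 (selenium-mediated Zweifel coupling with a carbamate-bearing alkenyllithium).** The alkenyllithium may be quenched by the acidic α-oxy allylic hydrogen, or PhSe+ may attack sluggishly. The fallback sets out from 27 and comes back at 36. Homologation of 27 with LiCHCl2 (CH2Cl2, n-BuLi, THF, −100 °C → rt) gives 2-[(2R,5R,6S,9R)-1-chloro-2,5,6,9,10-pentamethylundecyl]-4,4,5,5-tetramethyl-1,3,2-dioxaborolane F4. Oxidation with NaBO3 in THF/water gives (2R,5R,6S,9R)-2,5,6,9,10-pentamethylundecanal F5. Horner–Wadsworth–Emmons reaction with dimethyl (2-oxopropyl)phosphonate (LiCl, i-Pr2NEt, MeCN) gives (3E,5R,8R,9S,12R)-5,8,9,12,13-pentamethyltetradec-3-en-2-one F6. Corey–Bakshi–Shibata reduction with the (R)-methyl oxazaborolidine and catecholborane gives (2S,3E,5R,8R,9S,12R)-5,8,9,12,13-pentamethyltetradec-3-en-2-ol F7. NaH and ClC(O)N(i-Pr)2 then give 36.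

**Step 14 (lithiation–borylation of the allylic carbamate).** Borylation may occur at the γ-carbon, the boronate may revert, or stereospecificity may erode. The fallback reverses the partners so the carbenoid is not allylic; it sets out from 10 and 27 and comes back at 39.
- Ring partner: 10 is homologated with the (S)-stannane reagent and n-BuLi (as in step 10) to 4,4,5,5-tetramethyl-2-{(2R)-4-[(1S,3S)-2,2,3-trimethyl-6-methylidenecyclohexyl]butan-2-yl}-1,3,2-dioxaborolane F8. NaOH/H2O2 gives (2R)-4-[(1S,3S)-2,2,3-trimethyl-6-methylidenecyclohexyl]butan-2-ol F9. NaH and 2,4,6-triisopropylbenzoyl chloride give (2R)-4-[(1S,3S)-2,2,3-trimethyl-6-methylidenecyclohexyl]butan-2-yl 2,4,6-tri(propan-2-yl)benzoate F10.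
- Chain partner: 27 with 1-bromovinyllithium (vinyl bromide, LDA, −95 °C), then I2 and NaOMe, gives (3R,6R,7S,10R)-2-bromo-3,6,7,10,11-pentamethyldodec-1-ene F11. LDA gives (3R,6R,7S,10R)-3,6,7,10,11-pentamethyldodec-1-yne F12. Pinacolborane with catalytic Cp2Zr(H)Cl gives 4,4,5,5-tetramethyl-2-[(1E,3R,6R,7S,10R)-3,6,7,10,11-pentamethyldodec-1-en-1-yl]-1,3,2-dioxaborolane F13.
- Union: F10 is lithiated (s-BuLi, TMEDA, cyclopentyl methyl ether, −60 °C), F13 is added, and the alkenyl group migrates with inversion at the carbenoid carbon on warming to give 39.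

Further compounds
F1 | step 2 | (3S)-1-[bis(phenylsulfanyl)methyl]-2,2,3-trimethylcyclopentan-1-ol | C[C@H]1CCC(O)(C(Sc2ccccc2)Sc2ccccc2)C1(C)C
F2 | step 2 | (4S)-3,3,4-trimethyl-2-(phenylsulfanyl)cyclohexan-1-one | C[C@H]1CCC(=O)C(Sc2ccccc2)C1(C)C
F3 | step 2 | (2R,4S)-3,3,4-trimethyl-2-[2-(4,4,5,5-tetramethyl-1,3,2-dioxaborolan-2-yl)ethyl]cyclohexan-1-one | B1(OC(C)(C)C(C)(C)O1)CC[C@H]2C(=O)CC[C@H](C)C2(C)C
F4 | step 13 | 2-[(2R,5R,6S,9R)-1-chloro-2,5,6,9,10-pentamethylundecyl]-4,4,5,5-tetramethyl-1,3,2-dioxaborolane | ClC(B1OC(C)(C)C(C)(C)O1)[C@H](C)CC[C@@H](C)[C@@H](C)CC[C@@H](C)C(C)C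
F5 | step 13 | (2R,5R,6S,9R)-2,5,6,9,10-pentamethylundecanal | O=C[C@H](C)CC[C@@H](C)[C@@H](C)CC[C@@H](C)C(C)C
F6 | step 13 | (3E,5R,8R,9S,12R)-5,8,9,12,13-pentamethyltetradec-3-en-2-one | CC(=O)/C=C/[C@H](C)CC[C@@H](C)[C@@H](C)CC[C@@H](C)C(C)C
F7 | step 13 | (2S,3E,5R,8R,9S,12R)-5,8,9,12,13-pentamethyltetradec-3-en-2-ol | C[C@H](O)/C=C/[C@H](C)CC[C@@H](C)[C@@H](C)CC[C@@H](C)C(C)C
F8 | step 14 | 4,4,5,5-tetramethyl-2-{(2R)-4-[(1S,3S)-2,2,3-trimethyl-6-methylidenecyclohexyl]butan-2-yl}-1,3,2-dioxaborolane | B1(OC(C)(C)C(C)(C)O1)[C@H](C)CC[C@H]2C(=C)CC[C@H](C)C2(C)C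
F9 | step 14 | (2R)-4-[(1S,3S)-2,2,3-trimethyl-6-methylidenecyclohexyl]butan-2-ol | O[C@H](C)CC[C@H]1C(=C)CC[C@H](C)C1(C)C
F10 | step 14 | (2R)-4-[(1S,3S)-2,2,3-trimethyl-6-methylidenecyclohexyl]butan-2-yl 2,4,6-tri(propan-2-yl)benzoate | CC(C)c1cc(C(C)C)c(C(=O)O[C@H](C)CC[C@H]2C(=C)CC[C@H](C)C2(C)C)c(C(C)C)c1
F11 | step 14 | (3R,6R,7S,10R)-2-bromo-3,6,7,10,11-pentamethyldodec-1-ene | C=C(Br)[C@H](C)CC[C@@H](C)[C@@H](C)CC[C@@H](C)C(C)C
F12 | step 14 | (3R,6R,7S,10R)-3,6,7,10,11-pentamethyldodec-1-yne | C#C[C@H](C)CC[C@@H](C)[C@@H](C)CC[C@@H](C)C(C)C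
F13 | step 14 | 4,4,5,5-tetramethyl-2-[(1E,3R,6R,7S,10R)-3,6,7,10,11-pentamethyldodec-1-en-1-yl]-1,3,2-dioxaborolane | B1(OC(C)(C)C(C)(C)O1)/C=C/[C@H](C)CC[C@@H](C)[C@@H](C)CC[C@@H](C)C(C)C
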